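**Retrosynthetic overview**

- The target is ring A (2,4,6-trihydroxyphenyl) joined through the C1 ketone and the unbranched C2–C11 decamethylene chain to ring B (2-hydroxyphenyl). It has no stereocentre, and no ring is formed in the route: both arenes are bought and carried as methyl ethers.
- The strategy rests on C7, an unfunctionalised methylene in the middle of the chain between C6 and C8. C7 is introduced as the doubly nucleophilic carbon of bis(phenylsulfonyl)methane, so the chain is cut at C6–C7 and C7–C8.
- The C6 electrophile is the ring A bromoketone (C1–C6), from Friedel–Crafts acylation of 1,3,5-trimethoxybenzene. The C8 electrophile is the ring B butyl iodide (C8–C11), from a copper-catalysed Grignard coupling and halide exchange.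
- After the one-flask double alkylation, both sulfonyl groups are removed reductively from C7, and the four methyl ethers are cleaved last.

Key step: step 4

Remark: the chain is numbered from C1 (carbonyl carbon on ring A) to C11 (benzylic carbon on ring B); (2-methoxyphenyl)magnesium bromide is taken as the commercial THF solution.

**Route**

Step 1
Reactants: 1 6-bromohexanoyl chloride; 2 1,3,5-trimethoxybenzene
Product: 3 6-bromo-1-(2,4,6-trimethoxyphenyl)hexan-1-one
Conditions: SnCl4 (1.1 equiv), CH2Cl2, −10 °C → 0 °C; aqueous work-up
Reagents that add atoms: none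
Why: Friedel–Crafts acylation of a strongly activated, threefold-symmetric arene should stop cleanly at the mono-ketone (the acyl group deactivates the ring), and the mild Lewis acid at low temperature should spare both the ortho methoxy groups and the primary bromide.

Step 2
Reactants: 4 (2-methoxyphenyl)magnesium bromide; 5 1-bromo-4-chlorobutane
Product: 6 1-(4-chlorobutyl)-2-methoxybenzene
Conditions: Li2CuCl4 (3 mol %), THF/NMP, 0 °C → rt; 4 added slowly to 5 (1.5 equiv)
Reagents that add atoms: none
Why: Kochi-type copper-catalysed cross-coupling of an aryl Grignard reagent with a primary alkyl halide, in which the organocopper species displaces bromide far faster than chloride, so the chloride should survive as the handle for the next step.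

Step 3
Reactants: 6 1-(4-chlorobutyl)-2-methoxybenzene
Product: 7 1-(4-iodobutyl)-2-methoxybenzene
Conditions: NaI (3 equiv), acetone, reflux
Reagents that add atoms: sodium iodide, [Na+].[I-]
Why: Finkelstein SN2 halide exchange at an unhindered primary carbon, driven by precipitation of NaCl from acetone.

Step 4
Reactants: 8 bis(phenylsulfonyl)methane; 3 6-bromo-1-(2,4,6-trimethoxyphenyl)hexan-1-one; 7 1-(4-iodobutyl)-2-methoxybenzene
Product: 10 11-(2-methoxyphenyl)-7,7-bis(phenylsulfonyl)-1-(2,4,6-trimethoxyphenyl)undecan-1-one, via mono-alkylated bis-sulfone 9 (not isolated)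
Conditions: 8 (1.05 equiv), NaH (1.0 equiv), DMF, 0 °C → rt; 3 (1.0 equiv), n-Bu4NI (10 mol %), 60 °C; then Cs2CO3 (2 equiv), 7 (1.5 equiv), 80 °C
Reagents that add atoms: none
Why: NaH turns 8 into its sodium carbanion, which displaces bromide from C6 of 3 by SN2 to give 9; Cs2CO3 then removes the remaining acidic C7–H of 9 and the caesium carbanion displaces iodide from C8 of 7, so the carbon that becomes C7 forms the C6–C7 and C7–C8 bonds in one flask. The closest known reaction type is the sequential dialkylation of bis(phenylsulfonyl)methane, a methylene dianion equivalent, with two different primary halides. No ring is closed and no stereocentre arises, since C7 carries two identical sulfonyl groups. The step needs mono-alkylation to be complete before the second electrophile goes in; this should be secured by using no more than one equivalent of base together with the less reactive bromide first (the hindered anion of 9 cannot compete for 3), and by reserving the more reactive iodide and the caesium counter-ion for the slow second alkylation. It also needs the C1 ketone to stay out of the reaction: the bis-sulfonyl carbanions are many pK units less basic than a ketone enolate, so C2 should not be deprotonated and neither aldol chemistry nor 5-exo closure of C2 onto C6 is expected.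

Step 5
Reactants: 10 11-(2-methoxyphenyl)-7,7-bis(phenylsulfonyl)-1-(2,4,6-trimethoxyphenyl)undecan-1-one
Product: 11 11-(2-methoxyphenyl)-1-(2,4,6-trimethoxyphenyl)undecan-1-one
Conditions: Na/Hg (6% Na, excess), Na2HPO4, MeOH/THF, −20 °C → rt
Reagents that add atoms: none
Why: Reductive desulfonylation by electron transfer from sodium amalgam; the geminal bis-sulfone should lose the first benzenesulfinate easily (sulfonyl-stabilised carbanion, protonated by MeOH) and the resulting secondary alkyl phenyl sulfone the second more slowly, while the phosphate buffer keeps methoxide low and the twisted, electron-rich ring A ketone is expected to be reduced more slowly than the sulfones.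

Step 6
Reactants: 11 11-(2-methoxyphenyl)-1-(2,4,6-trimethoxyphenyl)undecan-1-one
Product: 12 11-(2-hydroxyphenyl)-1-(2,4,6-trihydroxyphenyl)undecan-1-one
Conditions: BBr3 (8 equiv), CH2Cl2, −78 °C → rt; then H2O, 0 °C
Reagents that add atoms: none
Why: BBr3 cleavage of aryl methyl ethers (Lewis acid complexation, then bromide attack on the methyl group); the two methoxy groups ortho to the C1 carbonyl are activated by chelation, the excess reagent and the time at room temperature serve the 4-methoxy group of ring A and the ring B ether, and the ketone and saturated chain are inert.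

**Compound list**

1 | 6-bromohexanoyl chloride | O=C(Cl)CCCCCBr | starting material
2 | 1,3,5-trimethoxybenzene | COc1cc(OC)cc(OC)c1 | starting material
3 | 6-bromo-1-(2,4,6-trimethoxyphenyl)hexan-1-one | COc1cc(OC)c(C(=O)CCCCCBr)c(OC)c1 | intermediate
4 | (2-methoxyphenyl)magnesium bromide (THF solution) | COc1ccccc1[Mg]Br | starting material
5 | 1-bromo-4-chlorobutane | ClCCCCBr | starting material
6 | 1-(4-chlorobutyl)-2-methoxybenzene | COc1ccccc1CCCCCl | intermediate
7 | 1-(4-iodobutyl)-2-methoxybenzene | COc1ccccc1CCCCI | intermediate
8 | bis(phenylsulfonyl)methane | O=S(=O)(CS(=O)(=O)c1ccccc1)c1ccccc1 | starting material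
9 | 7,7-bis(phenylsulfonyl)-1-(2,4,6-trimethoxyphenyl)heptan-1-one (mono-alkylated bis-sulfone, formed in the flask) | COc1cc(OC)c(C(=O)CCCCCC(S(=O)(=O)c2ccccc2)S(=O)(=O)c2ccccc2)c(OC)c1 | intermediate
10 | 11-(2-methoxyphenyl)-7,7-bis(phenylsulfonyl)-1-(2,4,6-trimethoxyphenyl)undecan-1-one | COc1ccccc1CCCCC(CCCCCC(=O)c1c(OC)cc(OC)cc1OC)(S(=O)(=O)c1ccccc1)S(=O)(=O)c1ccccc1 | intermediate
11 | 11-(2-methoxyphenyl)-1-(2,4,6-trimethoxyphenyl)undecan-1-one | COc1ccccc1CCCCCCCCCCC(=O)c1c(OC)cc(OC)cc1OC | intermediate
12 | 11-(2-hydroxyphenyl)-1-(2,4,6-trihydroxyphenyl)undecan-1-one | O=C(CCCCCCCCCCc1ccccc1O)c1c(O)cc(O)cc1O | target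

**Step count**

Total steps: 6. Longest linear sequence: 5 steps (4 → 6 → 7 → 10 → 11 → 12).

**Steps most likely to fail**

1. Step 4 (key step). The second alkylation may stall: the carbanion of 9 is hindered and strongly stabilised, so loss of HI from 7 or slow decomposition could outrun C7–C8 bond formation. The fallback sets out from 3 and 7 and uses the smaller, more nucleophilic commercial methyl (phenylsulfonyl)acetate as the C7 donor. Its sodium salt (NaH, DMF) is alkylated with 3 to racemic methyl 8-oxo-2-(phenylsulfonyl)-8-(2,4,6-trimethoxyphenyl)octanoate F1. A second alkylation with 7 (Cs2CO3, DMF) should give racemic methyl 2-[4-(2-methoxyphenyl)butyl]-8-oxo-2-(phenylsulfonyl)-8-(2,4,6-trimethoxyphenyl)octanoate F2. Krapcho dealkoxycarbonylation (LiCl, wet DMSO, 130 °C) should then give racemic 11-(2-methoxyphenyl)-7-(phenylsulfonyl)-1-(2,4,6-trimethoxyphenyl)undecan-1-one F3. Buffered Na/Hg as in step 5 removes the single sulfonyl group, and the route is rejoined at 11.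

2. Step 5. Electron transfer to the C1 aryl ketone (carbinol or pinacol formation) may compete while the slower second C–S cleavage at C7 is being driven to completion. The fallback sets out from 10 and takes the ketone out of play first. NaBH4 (MeOH/THF) should reduce it to racemic 11-(2-methoxyphenyl)-7,7-bis(phenylsulfonyl)-1-(2,4,6-trimethoxyphenyl)undecan-1-ol F4. Both sulfonyl groups can then be removed under forcing conditions (Mg turnings, MeOH, 50 °C) to give racemic 11-(2-methoxyphenyl)-1-(2,4,6-trimethoxyphenyl)undecan-1-ol F5. Oxidation of the benzylic alcohol with Dess–Martin periodinane (NaHCO3, CH2Cl2) returns to the route at 11.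

3. Step 6. Ether cleavage may stop before the 4-methoxy group of ring A (para to the acyl group) is removed, or the forcing needed for it may degrade the boron-chelated acylphloroglucinol. The fallback sets out from 8 and 7 and attaches ring A last as free phloroglucinol, so ring A never carries methyl ethers.
   - 8 is alkylated first with commercial methyl 6-bromohexanoate (NaH, DMF) to methyl 7,7-bis(phenylsulfonyl)heptanoate F6, then with 7 (Cs2CO3, DMF) to methyl 11-(2-methoxyphenyl)-7,7-bis(phenylsulfonyl)undecanoate F7.
   - Mg in MeOH removes both sulfonyl groups to give methyl 11-(2-methoxyphenyl)undecanoate F8.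
   - BBr3 (CH2Cl2) followed by aqueous LiOH cleaves the single unactivated aryl methyl ether and the ester to 11-(2-hydroxyphenyl)undecanoic acid F9.
   - Friedel–Crafts C-acylation of phloroglucinol with F9 in BF3·OEt2 at 80 °C should give 12 directly.

**Further compounds**

F1 | step 4 | methyl 8-oxo-2-(phenylsulfonyl)-8-(2,4,6-trimethoxyphenyl)octanoate (racemic) | COC(=O)C(CCCCCC(=O)c1c(OC)cc(OC)cc1OC)S(=O)(=O)c1ccccc1
F2 | step 4 | methyl 2-[4-(2-methoxyphenyl)butyl]-8-oxo-2-(phenylsulfonyl)-8-(2,4,6-trimethoxyphenyl)octanoate (racemic) | COC(=O)C(CCCCc1ccccc1OC)(CCCCCC(=O)c1c(OC)cc(OC)cc1OC)S(=O)(=O)c1ccccc1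
F3 | step 4 | 11-(2-methoxyphenyl)-7-(phenylsulfonyl)-1-(2,4,6-trimethoxyphenyl)undecan-1-one (racemic) | COc1ccccc1CCCCC(CCCCCC(=O)c1c(OC)cc(OC)cc1OC)S(=O)(=O)c1ccccc1
F4 | step 5 | 11-(2-methoxyphenyl)-7,7-bis(phenylsulfonyl)-1-(2,4,6-trimethoxyphenyl)undecan-1-ol (racemic) | COc1ccccc1CCCCC(CCCCCC(O)c1c(OC)cc(OC)cc1OC)(S(=O)(=O)c1ccccc1)S(=O)(=O)c1ccccc1
F5 | step 5 | 11-(2-methoxyphenyl)-1-(2,4,6-trimethoxyphenyl)undecan-1-ol (racemic) | COc1ccccc1CCCCCCCCCCC(O)c1c(OC)cc(OC)cc1OC
F6 | step 6 | methyl 7,7-bis(phenylsulfonyl)heptanoate | COC(=O)CCCCCC(S(=O)(=O)c1ccccc1)S(=O)(=O)c1ccccc1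
F7 | step 6 | methyl 11-(2-methoxyphenyl)-7,7-bis(phenylsulfonyl)undecanoate | COC(=O)CCCCCC(CCCCc1ccccc1OC)(S(=O)(=O)c1ccccc1)S(=O)(=O)c1ccccc1
F8 | step 6 | methyl 11-(2-methoxyphenyl)undecanoate | COC(=O)CCCCCCCCCCc1ccccc1OC
F9 | step 6 | 11-(2-hydroxyphenyl)undecanoic acid | OC(=O)CCCCCCCCCCc1ccccc1O
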